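**Plan**

- Core numbering: C1 (CH–O-angeloyl), C2 (CH2), C3 (C(OH)-isopropyl), C4 (ring-fusion CH), C5 (CH–O-anisoyl), C6 (CH2), C7 (olefinic C–CH3), C8 (olefinic CH), C9 (CH2), C10 (ring-fusion C–CH3). Ring A is the cyclopentane C1–C2–C3–C4–C10; ring B is the cycloheptene C4–C5–C6–C7–C8–C9–C10.
- Retrosynthetic cuts, in order: the C1–O and C5–O ester bonds, the C3–isopropyl bond, the ring bond C9–C10 (ring B), the C4–C5 bond between ring A and the side chain, and the C6–C7 bond inside the side chain.
- Enabling feature: C10 is the β-carbon of a ring A cyclopentenone (C3 carbonyl, C4 α-carbon, oxygenated C1 as γ-carbon) and C9–C8=C7(CH3) is an allyl unit. A silicon on C7 therefore lets C9 add to C10 and forces the ring B olefin to C7=C8.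
- Forward order: ring A is bought as a 4-silyloxycyclopentenone and given its C10 methyl and a C4 iodide. The C5–C9 chain (an allylsilane aldehyde made by Johnson–Claisen rearrangement) is joined at C4–C5 by a Nozaki–Hiyama–Kishi coupling. Ring B then closes, and the isopropyl group and the two esters come last.
- Stereochemistry: C1 from the purchased enone; C5 from the chiral chromium reagent of the coupling; C10 from attack anti to the C1 silyloxy group; C4 from protonation of the resulting enolate (trans fusion); C3 from addition to the ketone face opposite the C4–C5 bond and the angular methyl; the Z olefin of the angelate from angelic acid.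

Key step: step 10

Assumption 1: the silicon-bearing carbon C7 is carried as a mixture of both configurations from the Claisen product to the cyclisation precursor (left unspecified in those SMILES), because it becomes sp2 in the ring closure.

Assumption 2: the antipode of the oxazoline sulfonamide ligand used in the coupling is the one that delivers the 5S carbinol; the D-valinol-derived R ligand is written, and its mirror image is used if the sense of induction is the opposite.

**Route**

Step 1
Reactants: 1 (R)-4-(tert-butyldimethylsilyloxy)cyclopent-2-en-1-one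
Product: 2 (3R,4R)-4-(tert-butyldimethylsilyloxy)-3-methyl-1-(trimethylsilyloxy)cyclopent-1-ene (methyl trans to the silyloxy group)
Conditions: Me2CuLi (from MeLi, CuBr·SMe2), TMSCl, THF, −78 °C; then Et3N, aq. NaHCO3
Reagents that add atoms: lithium dimethylcuprate, [Li+].C[Cu-]C; chlorotrimethylsilane, C[Si](C)(C)Cl
Why: TMSCl-accelerated cuprate conjugate addition to a 4-silyloxycyclopentenone should occur anti to the silyloxy group, and silylation of the enolate as it forms keeps it from equilibrating towards the other α-carbon and expelling the β-silyloxy group; the new methyl-bearing centre becomes sp2 again in step 2.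

Step 2
Reactants: 2 (3R,4R)-4-(tert-butyldimethylsilyloxy)-3-methyl-1-(trimethylsilyloxy)cyclopent-1-ene
Product: 3 (R)-4-(tert-butyldimethylsilyloxy)-3-methylcyclopent-2-en-1-one
Conditions: Pd(OAc)2 (1.1 equiv), MeCN, rt
Reagents that add atoms: none
Why: Saegusa–Ito oxidation, in which the palladium enolate formed from the silyl enol ether undergoes β-hydride elimination of its only β-hydrogen (on the methyl-bearing carbon), so the enone should form regiospecifically on that side with the silyloxy stereocentre untouched.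

Step 3
Reactants: 3 (R)-4-(tert-butyldimethylsilyloxy)-3-methylcyclopent-2-en-1-one
Product: 4 (R)-4-(tert-butyldimethylsilyloxy)-2-iodo-3-methylcyclopent-2-en-1-one
Conditions: I2, pyridine, DMAP (cat.), CH2Cl2, 0 °C → rt
Reagents that add atoms: iodine, II
Why: α-iodination of an enone by reversible conjugate addition of the pyridine base, iodination of the enolate and elimination (iodine/pyridine method), a sequence known for 3-methylcycloalkenones that touches no stereocentre.

Step 4
Reactants: 5 ethyl 3-(trimethylsilyl)prop-2-ynoate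
Product: 6 ethyl (Z)-3-(trimethylsilyl)but-2-enoate
Conditions: Me2CuLi (from MeLi, CuBr·SMe2), THF, −78 °C; aq. NH4Cl
Reagents that add atoms: lithium dimethylcuprate, [Li+].C[Cu-]C
Why: syn carbocupration (conjugate addition) of the cuprate to the silyl ynoate at low temperature places the methyl group on the silicon-bearing carbon, and the olefin geometry (Z expected) has no bearing on the later steps.

Step 5
Reactants: 6 ethyl (Z)-3-(trimethylsilyl)but-2-enoate
Product: 7 (Z)-3-(trimethylsilyl)but-2-en-1-ol
Conditions: iBu2AlH (2.2 equiv), CH2Cl2, −78 → 0 °C; aq. potassium sodium tartrate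
Reagents that add atoms: none
Why: 1,2-reduction of an enoate to the allylic alcohol with the aluminium hydride, which should leave the vinylsilane and the olefin untouched.

Step 6
Reactants: 7 (Z)-3-(trimethylsilyl)but-2-en-1-ol, 8 triethyl orthoacetate
Product: 11 ethyl 3-methyl-3-(trimethylsilyl)pent-4-enoate (racemic), via mixed orthoester 9 (not isolated), via ketene acetal 10 (not isolated)
Conditions: EtCO2H (cat.), neat in excess 8, 140 °C, EtOH distilled off
Reagents that add atoms: none
Why: Johnson–Claisen rearrangement, in which orthoester exchange and loss of ethanol give ketene acetal 10 and its [3,3]-sigmatropic shift forms the C6–C7 bond at the silyl- and methyl-bearing olefin carbon, a standard entry to allylsilanes from γ-silyl allylic alcohols; the new quaternary centre is racemic, which is acceptable because it is destroyed in step 10.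

Step 7
Reactants: 11 ethyl 3-methyl-3-(trimethylsilyl)pent-4-enoate
Product: 12 3-methyl-3-(trimethylsilyl)pent-4-enal (racemic)
Conditions: iBu2AlH (1.1 equiv), CH2Cl2, −78 °C; aq. potassium sodium tartrate
Reagents that add atoms: none
Why: half-reduction of an ester at −78 °C, where the tetrahedral aluminium hemiacetal of this β-quaternary ester should persist until work-up and release the aldehyde (C5) without affecting the allylsilane.

Step 8
Reactants: 4 (R)-4-(tert-butyldimethylsilyloxy)-2-iodo-3-methylcyclopent-2-en-1-one, 12 3-methyl-3-(trimethylsilyl)pent-4-enal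
Product: 13 (4R)-4-(tert-butyldimethylsilyloxy)-2-[(1S)-1-hydroxy-3-methyl-3-(trimethylsilyl)pent-4-en-1-yl]-3-methylcyclopent-2-en-1-one (both epimers at the silicon-bearing carbon)
Conditions: CrCl2 (3 equiv), (R)-N-[2-(4-isopropyl-4,5-dihydrooxazol-2-yl)-6-methylphenyl]methanesulfonamide (3.3 equiv), Et3N, THF, rt; then NiCl2 (cat.), 4, 12 (1.5 equiv), rt
Reagents that add atoms: none
Why: Nozaki–Hiyama–Kishi coupling, in which zerovalent nickel inserts into the C–I bond of the α-iodoenone, transmetalation gives an alkenylchromium species that adds only to the aldehyde, and the chiral sulfonamide bound to trivalent chromium selects the aldehyde face, so that C5 is set by the reagent (5S) with little influence expected from the remote C1 centre.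

Step 9
Reactants: 13 (4R)-4-(tert-butyldimethylsilyloxy)-2-[(1S)-1-hydroxy-3-methyl-3-(trimethylsilyl)pent-4-en-1-yl]-3-methylcyclopent-2-en-1-one
Product: 14 (4R)-4-(tert-butyldimethylsilyloxy)-3-methyl-2-[(1S)-3-methyl-1-(triethylsilyloxy)-3-(trimethylsilyl)pent-4-en-1-yl]cyclopent-2-en-1-one (both epimers at the silicon-bearing carbon)
Conditions: TESCl, imidazole, DMF, 0 °C → rt
Reagents that add atoms: chlorotriethylsilane, CC[Si](Cl)(CC)CC
Why: standard silylation of a secondary allylic alcohol; a silyl ether is chosen at C5 because silyloxide is a poor leaving group from the enolate formed in step 10 (a carboxylate there would be expelled) and because it can later be removed in the presence of the C1 TBS ether.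

Step 10
Reactants: 14 (4R)-4-(tert-butyldimethylsilyloxy)-3-methyl-2-[(1S)-3-methyl-1-(triethylsilyloxy)-3-(trimethylsilyl)pent-4-en-1-yl]cyclopent-2-en-1-one
Product: 16 (1R,3aS,4S,8aR)-1-(tert-butyldimethylsilyloxy)-6,8a-dimethyl-4-(triethylsilyloxy)-1,3a,4,5,8,8a-hexahydroazulen-3(2H)-one (trans-fused; azulene positions 1, 2, 3, 3a, 4, 5, 6, 7, 8, 8a are core C1 to C10), via aluminium enolate 15 (not isolated)
Conditions: EtAlCl2 (2 equiv), toluene, −78 → −20 °C; then aq. NaHCO3 at −78 °C
Reagents that add atoms: none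
Why: EtAlCl2 binds the C3 carbonyl, the unsubstituted terminus C9 of the allylsilane adds to C10, the positive charge developing at C8 is stabilised by the C7–Si bond and is discharged by loss of the silyl group as Me3SiCl to give the C7=C8 olefin, and the chloro(ethyl)aluminium enolate 15 is protonated at C4 on work-up. The closest known reaction type is the Lewis-acid-mediated intramolecular Hosomi–Sakurai conjugate addition of allylsilanes tethered to cycloalkenones, used for five-, six- and seven-membered annulations, together with intermolecular Sakurai additions that create quaternary β-carbons on 3-methylcycloalkenones; an α-tether closing onto a fully substituted β-carbon is the less documented part. Ring B closes in the 7-endo-trig mode with respect to the enone (C4 and C10 both lie in the new ring), and the ring forces the new olefin to be cis. C10 should be set by attack anti to the C1 silyloxy group, and the 5S centre is matched with this because the rotamer with C5–H eclipsing the C10 methyl (minimal allylic 1,3-strain) holds C6 on that same face. C4 should be set by protonation of 15 on the face away from the angular methyl, which gives the trans ring fusion that a chair-like cycloheptene should also favour at equilibrium. The step needs 1,4- over 1,2-addition and closure faster than protodesilylation, which Lewis-acid (not fluoride) activation and the proton-scavenging ethyl–aluminium bond should secure, while silicon on C7 fixes the olefin position and lets both C7 epimers converge on one product.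

Step 11
Reactants: 16 (1R,3aS,4S,8aR)-1-(tert-butyldimethylsilyloxy)-6,8a-dimethyl-4-(triethylsilyloxy)-1,3a,4,5,8,8a-hexahydroazulen-3(2H)-one
Product: 17 (1R,3R,3aS,4S,8aR)-1-(tert-butyldimethylsilyloxy)-6,8a-dimethyl-3-(propan-2-yl)-4-(triethylsilyloxy)-1,2,3,3a,4,5,8,8a-octahydroazulen-3-ol
Conditions: iPrMgCl, CeCl3 (anhydrous), THF, −78 → −40 °C; aq. NH4Cl
Reagents that add atoms: isopropylmagnesium chloride, CC(C)[Mg]Cl
Why: organocerium 1,2-addition, whose low basicity should suppress enolisation of the ketone (and with it loss of the β-silyloxy groups) and hydride transfer; the reagent should attack the cyclopentanone face that carries the C4 hydrogen, opposite the C4–C5 bond, the angular methyl and the C1 silyloxy group, so that C3 forms with its hydroxyl cis to the angular methyl.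

Step 12
Reactants: 17 (1R,3R,3aS,4S,8aR)-1-(tert-butyldimethylsilyloxy)-6,8a-dimethyl-3-(propan-2-yl)-4-(triethylsilyloxy)-1,2,3,3a,4,5,8,8a-octahydroazulen-3-ol
Product: 18 (1R,3R,3aS,4S,8aR)-1-(tert-butyldimethylsilyloxy)-6,8a-dimethyl-3-(propan-2-yl)-1,2,3,3a,4,5,8,8a-octahydroazulene-3,4-diol
Conditions: PPTS (cat.), MeOH/CH2Cl2, 0 °C
Reagents that add atoms: none
Why: acid-catalysed methanolysis should cleave the secondary triethylsilyl ether much faster than the hindered TBS ether next to the quaternary carbon (standard TES/TBS differentiation), and the tertiary alcohol and the olefin tolerate this weak acid.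

Step 13
Reactants: 18 (1R,3R,3aS,4S,8aR)-1-(tert-butyldimethylsilyloxy)-6,8a-dimethyl-3-(propan-2-yl)-1,2,3,3a,4,5,8,8a-octahydroazulene-3,4-diol, 19 4-methoxybenzoyl chloride
Product: 20 (1R,3R,3aS,4S,8aR)-1-(tert-butyldimethylsilyloxy)-3-hydroxy-6,8a-dimethyl-3-(propan-2-yl)-1,2,3,3a,4,5,8,8a-octahydroazulen-4-yl 4-methoxybenzoate
Conditions: Et3N, DMAP (cat.), CH2Cl2, 0 °C → rt
Reagents that add atoms: none
Why: DMAP-catalysed acylation with the acid chloride should esterify the secondary C5 hydroxyl while the tertiary C3 hydroxyl stays free for steric reasons.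

Step 14
Reactants: 20 (1R,3R,3aS,4S,8aR)-1-(tert-butyldimethylsilyloxy)-3-hydroxy-6,8a-dimethyl-3-(propan-2-yl)-1,2,3,3a,4,5,8,8a-octahydroazulen-4-yl 4-methoxybenzoate
Product: 21 (1R,3R,3aS,4S,8aR)-1,3-dihydroxy-6,8a-dimethyl-3-(propan-2-yl)-1,2,3,3a,4,5,8,8a-octahydroazulen-4-yl 4-methoxybenzoate
Conditions: HF·pyridine, pyridine, THF, 0 °C → rt
Reagents that add atoms: none
Why: fluoride cleavage of the TBS ether with buffered HF·pyridine, conditions under which the aryl ester should neither migrate nor hydrolyse and the tertiary alcohol should not eliminate.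

Step 15
Reactants: 21 (1R,3R,3aS,4S,8aR)-1,3-dihydroxy-6,8a-dimethyl-3-(propan-2-yl)-1,2,3,3a,4,5,8,8a-octahydroazulen-4-yl 4-methoxybenzoate, 22 angelic acid ((2Z)-2-methylbut-2-enoic acid)
Product: 24 (1R,3R,3aS,4S,8aR)-3-hydroxy-4-[(4-methoxybenzoyl)oxy]-6,8a-dimethyl-3-(propan-2-yl)-1,2,3,3a,4,5,8,8a-octahydroazulen-1-yl (2Z)-2-methylbut-2-enoate (CNP0204191.1), via mixed anhydride 23 (not isolated)
Conditions: 2,4,6-trichlorobenzoyl chloride, Et3N, toluene, rt; then 21, 75 °C
Reagents that add atoms: none
Why: Yamaguchi esterification run without DMAP, in which the mixed anhydride 23 acylates the hindered secondary C1 hydroxyl on heating, a protocol chosen because it avoids the nucleophile-induced isomerisation of the angelate (Z) to the tiglate (E); the tertiary hydroxyl should not react.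

**Compound list**

1 | (R)-4-(tert-butyldimethylsilyloxy)cyclopent-2-en-1-one | O=C1C=C[C@H](O[Si](C)(C)C(C)(C)C)C1 | starting material
2 | (3R,4R)-4-(tert-butyldimethylsilyloxy)-3-methyl-1-(trimethylsilyloxy)cyclopent-1-ene | C[Si](C)(C)OC1=C[C@@H](C)[C@H](O[Si](C)(C)C(C)(C)C)C1 | intermediate
3 | (R)-4-(tert-butyldimethylsilyloxy)-3-methylcyclopent-2-en-1-one | CC1=CC(=O)C[C@H]1O[Si](C)(C)C(C)(C)C | intermediate
4 | (R)-4-(tert-butyldimethylsilyloxy)-2-iodo-3-methylcyclopent-2-en-1-one | CC1=C(I)C(=O)C[C@H]1O[Si](C)(C)C(C)(C)C | intermediate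
5 | ethyl 3-(trimethylsilyl)prop-2-ynoate | CCOC(=O)C#C[Si](C)(C)C | starting material
6 | ethyl (Z)-3-(trimethylsilyl)but-2-enoate | CCOC(=O)/C=C(/C)[Si](C)(C)C | intermediate
7 | (Z)-3-(trimethylsilyl)but-2-en-1-ol | OC/C=C(/C)[Si](C)(C)C | intermediate
8 | triethyl orthoacetate (1,1,1-triethoxyethane) | CC(OCC)(OCC)OCC | starting material
9 | 1,1-diethoxy-1-[(Z)-3-(trimethylsilyl)but-2-enyloxy]ethane (mixed orthoester) | CCOC(C)(OCC)OC/C=C(/C)[Si](C)(C)C | intermediate (not isolated)
10 | 1-ethoxy-1-[(Z)-3-(trimethylsilyl)but-2-enyloxy]ethene (ketene acetal) | C=C(OCC)OC/C=C(/C)[Si](C)(C)C | intermediate (not isolated)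
11 | ethyl 3-methyl-3-(trimethylsilyl)pent-4-enoate (racemic) | CCOC(=O)CC(C)(C=C)[Si](C)(C)C | intermediate
12 | 3-methyl-3-(trimethylsilyl)pent-4-enal (racemic) | O=CCC(C)(C=C)[Si](C)(C)C | intermediate
13 | (4R)-4-(tert-butyldimethylsilyloxy)-2-[(1S)-1-hydroxy-3-methyl-3-(trimethylsilyl)pent-4-en-1-yl]-3-methylcyclopent-2-en-1-one (both epimers at the silicon-bearing carbon) | C=CC(C)([Si](C)(C)C)C[C@H](O)C1=C(C)[C@H](O[Si](C)(C)C(C)(C)C)CC1=O | intermediate
14 | (4R)-4-(tert-butyldimethylsilyloxy)-3-methyl-2-[(1S)-3-methyl-1-(triethylsilyloxy)-3-(trimethylsilyl)pent-4-en-1-yl]cyclopent-2-en-1-one (both epimers at the silicon-bearing carbon) | C=CC(C)([Si](C)(C)C)C[C@H](O[Si](CC)(CC)CC)C1=C(C)[C@H](O[Si](C)(C)C(C)(C)C)CC1=O | intermediate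
15 | chloro(ethyl)aluminium enolate of ketone 16 (C3–O–Al, C3=C4) | CC[Al](Cl)OC1=C2[C@@H](O[Si](CC)(CC)CC)CC(C)=CC[C@@]2(C)[C@H](O[Si](C)(C)C(C)(C)C)C1 | intermediate (not isolated)
16 | (1R,3aS,4S,8aR)-1-(tert-butyldimethylsilyloxy)-6,8a-dimethyl-4-(triethylsilyloxy)-1,3a,4,5,8,8a-hexahydroazulen-3(2H)-one | CC(C)(C)[Si](C)(C)O[C@@H]1CC(=O)[C@@H]2[C@@H](O[Si](CC)(CC)CC)CC(C)=CC[C@]21C | intermediate
17 | (1R,3R,3aS,4S,8aR)-1-(tert-butyldimethylsilyloxy)-6,8a-dimethyl-3-(propan-2-yl)-4-(triethylsilyloxy)-1,2,3,3a,4,5,8,8a-octahydroazulen-3-ol | CC(C)(C)[Si](C)(C)O[C@@H]1C[C@@](O)(C(C)C)[C@@H]2[C@@H](O[Si](CC)(CC)CC)CC(C)=CC[C@]21C | intermediate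
18 | (1R,3R,3aS,4S,8aR)-1-(tert-butyldimethylsilyloxy)-6,8a-dimethyl-3-(propan-2-yl)-1,2,3,3a,4,5,8,8a-octahydroazulene-3,4-diol | CC(C)(C)[Si](C)(C)O[C@@H]1C[C@@](O)(C(C)C)[C@@H]2[C@@H](O)CC(C)=CC[C@]21C | intermediate
19 | 4-methoxybenzoyl chloride | COc1ccc(cc1)C(Cl)=O | starting material
20 | (1R,3R,3aS,4S,8aR)-1-(tert-butyldimethylsilyloxy)-3-hydroxy-6,8a-dimethyl-3-(propan-2-yl)-1,2,3,3a,4,5,8,8a-octahydroazulen-4-yl 4-methoxybenzoate | CC(C)(C)[Si](C)(C)O[C@@H]1C[C@@](O)(C(C)C)[C@@H]2[C@@H](OC(=O)c3ccc(OC)cc3)CC(C)=CC[C@]21C | intermediate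
21 | (1R,3R,3aS,4S,8aR)-1,3-dihydroxy-6,8a-dimethyl-3-(propan-2-yl)-1,2,3,3a,4,5,8,8a-octahydroazulen-4-yl 4-methoxybenzoate | O[C@@H]1C[C@@](O)(C(C)C)[C@@H]2[C@@H](OC(=O)c3ccc(OC)cc3)CC(C)=CC[C@]21C | intermediate
22 | angelic acid, (2Z)-2-methylbut-2-enoic acid | C/C=C(/C)C(=O)O | starting material
23 | (2Z)-2-methylbut-2-enoic 2,4,6-trichlorobenzoic anhydride | C/C=C(/C)C(=O)OC(=O)c1c(Cl)cc(Cl)cc1Cl | intermediate (not isolated)
24 | (1R,3R,3aS,4S,8aR)-3-hydroxy-4-[(4-methoxybenzoyl)oxy]-6,8a-dimethyl-3-(propan-2-yl)-1,2,3,3a,4,5,8,8a-octahydroazulen-1-yl (2Z)-2-methylbut-2-enoate | C/C=C(/C)C(=O)O[C@@H]1C[C@@](O)(C(C)C)[C@@H]2[C@@H](OC(=O)c3ccc(OC)cc3)CC(C)=CC[C@]21C | target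

**Step count**

Total: 15 steps.
Longest linear sequence: 12 steps (compound 5 through steps 4 to 15); the ring A branch from compound 1 is 11 steps.

**Steps most likely to fail**

1. Step 10 (ring B closure). The allylsilane may add to the C3 carbonyl instead (1,2-addition, also a seven-membered closure), or lose silicon by protonation before it reaches the fully substituted C10. The enolate may also be protonated on the face that gives the cis ring fusion.
Fallback, setting out from 4 and returning at 16: the chromium-mediated coupling of step 8 (CrCl2, the sulfonamide ligand, NiCl2 cat.) is run with 3-methylbut-3-enal F1, freshly made from 3-methylbut-3-en-1-ol with Dess–Martin periodinane. This should give (4R)-4-(tert-butyldimethylsilyloxy)-2-[(1S)-1-hydroxy-3-methylbut-3-en-1-yl]-3-methylcyclopent-2-en-1-one F2, which is silylated (TESCl, imidazole) to (4R)-4-(tert-butyldimethylsilyloxy)-3-methyl-2-[(1S)-3-methyl-1-(triethylsilyloxy)but-3-en-1-yl]cyclopent-2-en-1-one F3. Intermolecular conjugate allylation at C10 with the cuprate made from allylmagnesium bromide and CuBr·SMe2 (entry anti to the C1 silyloxy group) and protonation on work-up should give (2S,3R,4R)-4-(tert-butyldimethylsilyloxy)-3-methyl-2-[(1S)-3-methyl-1-(triethylsilyloxy)but-3-en-1-yl]-3-(prop-2-en-1-yl)cyclopentan-1-one F4. Ring-closing metathesis with the second-generation Hoveyda–Grubbs catalyst in toluene at 80 °C then forms the C7=C8 olefin of ring B and returns to ketone 16.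

2. Step 8 (coupling and C5). Reagent control at C5 may be weak with this α-iodoenone, or the iodide may be reduced before it couples.
Fallback, setting out from 4 and 12 and returning at 13: the coupling is run without the ligand (CrCl2, NiCl2 cat., DMF), which should give both C5 epimers. Compound 13 is separated from (4R)-4-(tert-butyldimethylsilyloxy)-2-[(1R)-1-hydroxy-3-methyl-3-(trimethylsilyl)pent-4-en-1-yl]-3-methylcyclopent-2-en-1-one F5. F5 is inverted by Mitsunobu esterification (4-nitrobenzoic acid, PPh3, diisopropyl azodicarboxylate, THF, 0 °C) to (1S)-1-[(3R)-3-(tert-butyldimethylsilyloxy)-2-methyl-5-oxocyclopent-1-en-1-yl]-3-methyl-3-(trimethylsilyl)pent-4-en-1-yl 4-nitrobenzoate F6. Methanolysis of F6 (K2CO3, MeOH, 0 °C) returns 13, so C5 is set by separation and inversion, not by the reagent.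

3. Step 11 (isopropyl addition). The organometallic may enolise the hindered ketone, with return of ketone or loss of a β-silyloxy group, or the isopropyl reagent may transfer hydride.
Fallback, setting out from 16 and returning at 17: isopropenylmagnesium bromide with CeCl3 (an sp2 nucleophile that is smaller and cannot deliver hydride) should add from the same face to give (1R,3S,3aS,4S,8aR)-1-(tert-butyldimethylsilyloxy)-6,8a-dimethyl-3-(prop-1-en-2-yl)-4-(triethylsilyloxy)-1,2,3,3a,4,5,8,8a-octahydroazulen-3-ol F7. Hydrogenation of F7 over RhCl(PPh3)3 (H2, benzene) should saturate the 1,1-disubstituted olefin in preference to the trisubstituted ring olefin and give 17.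

**Further compounds**

F1 | step 10 | 3-methylbut-3-enal | C=C(C)CC=O
F2 | step 10 | (4R)-4-(tert-butyldimethylsilyloxy)-2-[(1S)-1-hydroxy-3-methylbut-3-en-1-yl]-3-methylcyclopent-2-en-1-one | C=C(C)C[C@H](O)C1=C(C)[C@H](O[Si](C)(C)C(C)(C)C)CC1=O
F3 | step 10 | (4R)-4-(tert-butyldimethylsilyloxy)-3-methyl-2-[(1S)-3-methyl-1-(triethylsilyloxy)but-3-en-1-yl]cyclopent-2-en-1-one | C=C(C)C[C@H](O[Si](CC)(CC)CC)C1=C(C)[C@H](O[Si](C)(C)C(C)(C)C)CC1=O
F4 | step 10 | (2S,3R,4R)-4-(tert-butyldimethylsilyloxy)-3-methyl-2-[(1S)-3-methyl-1-(triethylsilyloxy)but-3-en-1-yl]-3-(prop-2-en-1-yl)cyclopentan-1-one | CC(C)(C)[Si](C)(C)O[C@@H]1CC(=O)[C@H]([C@@H](O[Si](CC)(CC)CC)CC(C)=C)[C@]1(CC=C)C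
F5 | step 8 | (4R)-4-(tert-butyldimethylsilyloxy)-2-[(1R)-1-hydroxy-3-methyl-3-(trimethylsilyl)pent-4-en-1-yl]-3-methylcyclopent-2-en-1-one | C=CC(C)([Si](C)(C)C)C[C@@H](O)C1=C(C)[C@H](O[Si](C)(C)C(C)(C)C)CC1=O
F6 | step 8 | (1S)-1-[(3R)-3-(tert-butyldimethylsilyloxy)-2-methyl-5-oxocyclopent-1-en-1-yl]-3-methyl-3-(trimethylsilyl)pent-4-en-1-yl 4-nitrobenzoate | C=CC(C)([Si](C)(C)C)C[C@H](OC(=O)c1ccc(cc1)[N+](=O)[O-])C1=C(C)[C@H](O[Si](C)(C)C(C)(C)C)CC1=O
F7 | step 11 | (1R,3S,3aS,4S,8aR)-1-(tert-butyldimethylsilyloxy)-6,8a-dimethyl-3-(prop-1-en-2-yl)-4-(triethylsilyloxy)-1,2,3,3a,4,5,8,8a-octahydroazulen-3-ol | CC(C)(C)[Si](C)(C)O[C@@H]1C[C@@](O)(C(C)=C)[C@@H]2[C@@H](O[Si](CC)(CC)CC)CC(C)=CC[C@]21C
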